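The runs stem from a simulated flask with constants of no real substance; scatter was added.

Per minute, as a fraction of the charge, follow the dissolving first. Here is the flask and what its autumn run has shown so far.

- autumn: solid substrate 0.80 M; the very flask that is asked about, followed so far
- flask: solid substrate 0.80 M; time 25 min

autumn run (percent of the solid substrate charged)

| time / min | target / % | starting material / % |
|---|---|---|
| 1.00 | 0 | 3.7 |
| 2.50 | 2.1 | 9.9 |
| 5.00 | 9.6 | 16.4 |
| 12.0 | 34.2 | 21.3 |

(each reading ± 1 percentage point)

- solid, in amounts per volume of the solution: solid substrate
- the numbers in the tables scatter with a standard deviation of 1 percentage point
- steps that have been proposed: starting material -> target; starting material -> side product; solid substrate <-> starting material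
- at the start none of the solid substrate is in solution
- starting material means what is dissolved; the solid is not counted in it

- the target standing at 25 min, as a percentage of the solid substrate charged
- concentration of starting material in solution at 25 min, in percent of saturation

What has entered solution stands as target, starting material and side product; the readings show the first two, so their sum counts short by the side product. In the autumn run that sum stands at 55.5% by 12.0 min. My first reckoning is therefore a steady feed of 0.0463 /min, which would use up the solid substrate in 21.6 min.

Now put that answer back in, because the steady feed is the weak link. The readings give 0.0520 /min up to 5.00 min but a slower 0.0421 /min after it. At the slower feed the remainder lasts until 22.6 min. Call this the solid lifetime, the time at which the last solid has dissolved; the unseen side product makes it read somewhat long, and it is still shorter than 25 min.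

Between the last two readings the target grew by 0.186 /min of the dissolved starting material. Over the last 2.40 min I therefore let the starting material fall from 21.3% to 13.5%. That leaves 86.5% for target and side product together.

This share is higher than the target in the forecast, which stands at 73% (60% to 85%), with saturation at 15% (6% to 30%). Of the dissolved level it says: “That plateau is a balance between feed and consumption, not saturation”.

The flask gives target 81.7% and starting material at 10.3% of saturation, with solid substrate 0% and side product 8.17% at 25.0 min.

    starting material → target (k = 0.00310 /s)
    starting material → side product (k = 3.10 × 10⁻⁴ /s)
    solid substrate ⇌ starting material, rate k3*(cs3 - [starting material]) while solid is left; crystals form when [starting material] > cs3 (solubility = 0.790 M, k = 9.70 × 10⁻⁴ /s)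

Carry the lifetime to a neighbour charged with 1.4 M. Taking the same feed per volume, the lifetime stretches with the charge to 39.5 min, so 36.7% of its solid should remain at 25 min. That neighbour holds 33.3% solid substrate and 12.5% starting material then, and its target stands at 49.3%.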